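**Plan**

- Retrosynthesis: the four phenols are traced back to methyl ethers and each resorcinol ring to a 5-alkylcyclohexane-1,3-dione. In each ring two C–C bonds are cut (resorcinol numbering): C4–C5, next to the chain-bearing carbon, and C2–C3, between an oxygenated carbon and the CH flanked by both oxygens. This releases dimethyl malonate and a methyl enone; the two enone C=C bonds are then cut back to hexadecanedial and an acetonyl ylide.
- Enabling feature: in each benzene ring the chain terminus (C1 or C14 of the tetradecane) sits on ring carbon C5, meta to both hydroxylated carbons C1 and C3. This is the pattern of a cyclohexane-1,3-dione whose C5 was the β-carbon of an alk-3-en-2-one, so no substitution on an aromatic ring is needed.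
- Forward: the C16 diol is oxidised and extended at both ends to the C22 bis-enone, so the whole chain is in place before any ring exists. Both six-membered rings then close in one operation, followed by ester hydrolysis–decarboxylation, iodine–methanol aromatisation and BBr3 demethylation.
- Stereochemistry: the target is achiral; the E-alkenes and the sp3 centres made in the annulation are consumed on the way, so nothing has to be controlled.

Key step: step 3

Remark: the cyclic 1,3-diones 7, 8 and 9 are written as diketo tautomers although they should exist largely as enols; the sp3 centres of 6, 7, 8 and 10 arise as mixtures and are written without configuration.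

Step 1
Reactants: 1 hexadecane-1,16-diol
Product: 2 hexadecanedial
Conditions: IBX (2-iodoxybenzoic acid, 3 equiv per OH), EtOAc, 80 °C; filter, concentrate, use directly
Reagents that add atoms: none
Why: IBX oxidation (hypervalent-iodine alcohol oxidation) should take both primary alcohols to the aldehyde level without over-oxidation in the absence of water, the diol dissolving in hot EtOAc while the reagent and its reduced form stay insoluble and are filtered off; no stereocentre is formed.

Step 2
Reactants: 2 hexadecanedial; 3 acetonyl ylide 1-(triphenylphosphoranylidene)propan-2-one
Product: 4 bis-enone (3E,19E)-docosa-3,19-diene-2,21-dione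
Conditions: 3 (2.4 equiv), toluene, 90 °C
Reagents that add atoms: none
Why: Wittig olefination with a ketone-stabilised ylide is selective for aldehydes, should give the E-enone at both termini through reversible oxaphosphetane formation, and leaves the product enone untouched.

Step 3
Reactants: 4 bis-enone (3E,19E)-docosa-3,19-diene-2,21-dione; 5 dimethyl malonate
Product: 7 bis(dione ester) dimethyl 6,6'-(tetradecane-1,14-diyl)bis(2,4-dioxocyclohexane-1-carboxylate), via bis-Michael tetraester 6 (not isolated)
Conditions: 5 (2.4 equiv), NaOMe (2.4 equiv), MeOH–THF, 65 °C; then aq HCl, 0 °C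
Reagents that add atoms: none
Why: Methoxide generates the malonate anion, which adds 1,4 to each E-enone at its β-carbon (C4 and C19 of 4) to give tetraester 6; proton transfer then places the ketone enolate on the terminal methyl group, whose carbon attacks one of the two geminal ester carbonyls and expels methoxide. The closest known reaction type is the Michael–Claisen annulation of an alk-3-en-2-one with a malonic ester that leads to dimedone and to 5-alkylcyclohexane-1,3-diones, run here at both ends of one chain. Each of the two rings closes in the same way, by a 6-exo-trig C-acylation in which the attacked ester C=O lies outside the forming ring; the internal α-CH2 enolate could only reach a four-membered ring and is unproductive. The new sp3 centres (C1 and C6 of each ring) are under no control and need none: C1 equilibrates through the enol, C6 later becomes an aromatic carbon, and the target is achiral. The selectivities required are conjugate over carbonyl addition and complete conversion of both termini; the stabilised, reversibly adding malonate anion secures the first, and the irreversible deprotonation of each acidic cyclic β-diketone by methoxide secures the second, the fourteen-methylene tether keeping the two ends from interfering.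

Step 4
Reactants: 7 bis(dione ester) dimethyl 6,6'-(tetradecane-1,14-diyl)bis(2,4-dioxocyclohexane-1-carboxylate)
Product: 9 bis-dione 5,5'-(tetradecane-1,14-diyl)bis(cyclohexane-1,3-dione), via bis(β-keto acid) 8 (not isolated)
Conditions: aq NaOH (2 M), MeOH, 80 °C; then HCl to pH 1, 90 °C
Reagents that add atoms: none
Why: Saponification of the β-keto ester and acid-promoted decarboxylation of the β-keto acid through its cyclic six-membered transition state (ketonic hydrolysis, as in the preparation of dimedone) should remove both ester groups, the ring surviving hot base because the 1,3-dione is present as its unreactive enolate; the earlier sp3 centres vanish as C5 of each ring becomes a symmetric carbon.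

Step 5
Reactants: 9 bis-dione 5,5'-(tetradecane-1,14-diyl)bis(cyclohexane-1,3-dione)
Product: 11 tetramethyl ether 1,14-bis(3,5-dimethoxyphenyl)tetradecane, via bis(3-methoxycyclohex-2-enone) 10 (not isolated)
Conditions: I2 (2.2 equiv per ring), MeOH, 65 °C
Reagents that add atoms: methanol, CO
Why: Iodine–methanol oxidative aromatisation of cyclohexane-1,3-diones, in which the HI formed catalyses enol etherification to the vinylogous ester 10 and on to the methoxy dienol ether, and α-iodination followed by loss of HI then aromatises each ring with both oxygens kept as methyl ethers.

Step 6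
Reactants: 11 tetramethyl ether 1,14-bis(3,5-dimethoxyphenyl)tetradecane
Product: 12 bisnorstriatol, 5,5'-(tetradecane-1,14-diyl)bis(benzene-1,3-diol)
Conditions: BBr3 (6 equiv), CH2Cl2, −78 °C to rt; then H2O, 0 °C
Reagents that add atoms: none
Why: BBr3 cleavage of aryl methyl ethers (Lewis acid–base adduct, bromide attack on the methyl group, hydrolysis of the aryloxyboron species on work-up) is general for 3,5-dimethoxyalkylbenzenes, and the saturated chain offers no competing site.

**Compound list**

1 | hexadecane-1,16-diol | OCCCCCCCCCCCCCCCCO | starting material
2 | hexadecanedial | O=CCCCCCCCCCCCCCCC=O | intermediate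
3 | 1-(triphenylphosphoranylidene)propan-2-one | CC(=O)C=P(c1ccccc1)(c1ccccc1)c1ccccc1 | starting material
4 | (3E,19E)-docosa-3,19-diene-2,21-dione | CC(=O)/C=C/CCCCCCCCCCCCCC/C=C/C(C)=O | intermediate
5 | dimethyl malonate | COC(=O)CC(=O)OC | starting material
6 | tetramethyl 2,17-bis(2-oxopropyl)octadecane-1,1,18,18-tetracarboxylate (bis-Michael tetraester, mixture of diastereomers) | COC(=O)C(C(=O)OC)C(CC(C)=O)CCCCCCCCCCCCCCC(CC(C)=O)C(C(=O)OC)C(=O)OC | intermediate (not isolated)
7 | dimethyl 6,6'-(tetradecane-1,14-diyl)bis(2,4-dioxocyclohexane-1-carboxylate) (mixture of diastereomers) | COC(=O)C1C(=O)CC(=O)CC1CCCCCCCCCCCCCCC1CC(=O)CC(=O)C1C(=O)OC | intermediate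
8 | 6,6'-(tetradecane-1,14-diyl)bis(2,4-dioxocyclohexane-1-carboxylic acid) (mixture of diastereomers) | OC(=O)C1C(=O)CC(=O)CC1CCCCCCCCCCCCCCC1CC(=O)CC(=O)C1C(=O)O | intermediate (not isolated)
9 | 5,5'-(tetradecane-1,14-diyl)bis(cyclohexane-1,3-dione) | O=C1CC(=O)CC(C1)CCCCCCCCCCCCCCC1CC(=O)CC(=O)C1 | intermediate
10 | 5,5'-(tetradecane-1,14-diyl)bis(3-methoxycyclohex-2-en-1-one) (mixture of diastereomers) | COC1=CC(=O)CC(C1)CCCCCCCCCCCCCCC1CC(=O)C=C(OC)C1 | intermediate (not isolated)
11 | 1,14-bis(3,5-dimethoxyphenyl)tetradecane | COc1cc(OC)cc(CCCCCCCCCCCCCCc2cc(OC)cc(OC)c2)c1 | intermediate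
12 | bisnorstriatol, 5,5'-(tetradecane-1,14-diyl)bis(benzene-1,3-diol) | Oc1cc(O)cc(CCCCCCCCCCCCCCc2cc(O)cc(O)c2)c1 | target

**Summary**

Total step count: 6. Longest linear sequence: 6 steps (1 to 12).

Steps most likely to fail:

Step 3. The double annulation may stall with one terminus left at the enone or open Michael stage. Ketone enolates of the poorly soluble C22 bis-enone may also add to enones of other chains and give oligomers. The fallback supplies the ring atoms by the other classical pairing, an enoate with an acetoacetate. It sets out from dialdehyde 2: double Wittig olefination with methyl (triphenylphosphoranylidene)acetate in toluene at 80 °C would give dimethyl (2E,18E)-icosa-2,18-dienedioate F1. Methyl acetoacetate and NaOMe in MeOH at reflux would then add through the central carbon to both β-carbons, giving dimethyl 3,18-bis(1-methoxy-1,3-dioxobutan-2-yl)icosanedioate F2. Its acetyl methyl groups close both rings by Dieckmann-type attack on the chain esters, and acidification brings the route back at bis(dione ester) 7.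

Step 5. Etherification may remain incomplete, one ring may fail to aromatise cleanly, or the electron-rich dimethoxyarene may be iodinated in the ring. The fallback moves the dehydrogenation one stage earlier and uses bromine, with no methyl ethers. It sets out from 7: Br2 (1 equiv per ring) in DMF at 0 °C should brominate each enolised β-diketone at C3, giving dimethyl 3,3'-dibromo-6,6'-(tetradecane-1,14-diyl)bis(2,4-dioxocyclohexane-1-carboxylate) F3. On warming to about 80 °C this should lose HBr to give dimethyl 6,6'-(tetradecane-1,14-diyl)bis(2,4-dihydroxybenzoate) F4. Aqueous NaOH at reflux under N2, then acidification, would saponify the esters to 6,6'-(tetradecane-1,14-diyl)bis(2,4-dihydroxybenzoic acid) F5. This β-resorcylic acid decarboxylates readily, and the route is rejoined at target 12.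

Step 2. The weakly nucleophilic keto-stabilised ylide may olefinate so slowly that aldol self-condensation of the enolisable dialdehyde competes and one terminus stays at the aldehyde stage. The fallback forms the enone double bonds by alkene cross-metathesis instead. It sets out from 2: methylenation with Ph3P=CH2 (from methyltriphenylphosphonium bromide and KOtBu, THF, 0 °C), which is fast at low temperature, would give octadeca-1,17-diene F6. Cross-metathesis with excess but-3-en-2-one and the second-generation Grubbs catalyst in CH2Cl2 at 40 °C, with loss of ethene, would deliver the E,E bis-enone and rejoin the route at 4.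

**Further compounds**

F1 | step 3 | dimethyl (2E,18E)-icosa-2,18-dienedioate | COC(=O)/C=C/CCCCCCCCCCCCCC/C=C/C(=O)OC
F2 | step 3 | dimethyl 3,18-bis(1-methoxy-1,3-dioxobutan-2-yl)icosanedioate (mixture of diastereomers) | COC(=O)CC(C(C(C)=O)C(=O)OC)CCCCCCCCCCCCCCC(CC(=O)OC)C(C(C)=O)C(=O)OC
F3 | step 5 | dimethyl 3,3'-dibromo-6,6'-(tetradecane-1,14-diyl)bis(2,4-dioxocyclohexane-1-carboxylate) (mixture of diastereomers) | COC(=O)C1C(=O)C(Br)C(=O)CC1CCCCCCCCCCCCCCC1CC(=O)C(Br)C(=O)C1C(=O)OC
F4 | step 5 | dimethyl 6,6'-(tetradecane-1,14-diyl)bis(2,4-dihydroxybenzoate) | COC(=O)c1c(O)cc(O)cc1CCCCCCCCCCCCCCc1cc(O)cc(O)c1C(=O)OC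
F5 | step 5 | 6,6'-(tetradecane-1,14-diyl)bis(2,4-dihydroxybenzoic acid) | OC(=O)c1c(O)cc(O)cc1CCCCCCCCCCCCCCc1cc(O)cc(O)c1C(=O)O
F6 | step 2 | octadeca-1,17-diene | C=CCCCCCCCCCCCCCCC=C
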